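Ring B is cut at B4–B5 and B6–B1, with B3–B4 closing last. B5 (methyl) and B6 (methoxy, next to B1, which carries the methylene bridge) are neighbours and form a hidden 1-methoxypropyne; B1 to B4 come from a cyclobutenone whose carbon 2 already bears the bridge carbon as CH2OMe. One thermal benzannulation builds the hexasubstituted ring with its three oxygens differentiated (free OH, OMe, silyl ether). The precursor is 2-(methoxymethyl)-3-(triisopropylsiloxy)cyclobut-2-enone: the oxygen at carbon 3 is silylated, not alkylated, so that fluoride, not a Lewis acid that the trioxygenated benzylic ether would not survive, frees B2–OH. Acylation through ester photo-rearrangement, desilylation and quinone-methide union with resolved (R)-ring A finish the route.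

Key step: step 4

Labels: B1 carries the CH2 bridge, B2 OH, B3 butanoyl, B4 OH, B5 methyl, B6 OMe.
Assumption: the enol forms drawn for the ring A triones and for the target stand for rapidly equilibrating tautomers; this does not affect the quaternary carbon, which is (R) throughout (CIP order: butanoyl-side enol carbon > other enol carbon > prenyl CH2 > methyl).

Step 1
Reactants: 1 3-methoxyprop-1-yne
Product: 3 [(3-methoxyprop-1-yn-1-yl)oxy]tri(propan-2-yl)silane, via lithium ynolate 2 (not isolated)
Conditions: n-BuLi, THF, −78 °C; LiOOt-Bu (from t-BuOOH and LiN(SiMe3)2), −78 → 0 °C; iPr3SiOTf, −78 → 0 °C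
Reagents that add atoms: tert-butyl hydroperoxide, CC(C)(C)OO; triisopropylsilyl trifluoromethanesulfonate, CC(C)[Si](OS(=O)(=O)C(F)(F)F)(C(C)C)C(C)C
Why: Oxidation of the lithium acetylide by lithium tert-butyl peroxide (electrophilic oxygen transfer to the alkynyl carbanion) should give ynolate 2, whose O-silylation with the bulky silyl triflate is the established route to siloxyalkynes; the ynolate is kept at or below 0 °C so that the neighbouring methoxy group is not expelled.

Step 2
Reactants: 3 [(3-methoxyprop-1-yn-1-yl)oxy]tri(propan-2-yl)silane; 4 acetyl chloride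
Product: 6 2-(methoxymethyl)-3-{[tri(propan-2-yl)silyl]oxy}cyclobut-2-en-1-one, via ketene 5 (not isolated)
Conditions: Et3N, Et2O, 0 °C → rt (4 added slowly)
Reagents that add atoms: none
Why: Ketene–alkyne [2+2] cycloaddition: ketene 5, released from 4 by dehydrochlorination, is attacked at its carbonyl carbon by the nucleophilic methoxymethyl-bearing carbon of the siloxyalkyne, which fixes the siloxy group at ring carbon 3 and the methoxymethyl group at ring carbon 2.

Step 3
Reactants: 7 2-chloro-1,1-dimethoxyethane
Product: 9 1-methoxyprop-1-yne, via sodium methoxyacetylide 8 (not isolated)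
Conditions: NaNH2 (3 equiv), liq. NH3, −33 °C; MeI
Reagents that add atoms: iodomethane, CI
Why: Twofold base-induced elimination (HCl, then methanol) with deprotonation should give acetylide 8, whose C-methylation in the same flask is a standard acetylide alkylation leading to 1-alkoxyalk-1-ynes.

Step 4
Reactants: 6 2-(methoxymethyl)-3-{[tri(propan-2-yl)silyl]oxy}cyclobut-2-en-1-one; 9 1-methoxyprop-1-yne
Product: 14 3-methoxy-4-(methoxymethyl)-2-methyl-5-{[tri(propan-2-yl)silyl]oxy}phenol, via vinylketene 10 (not isolated), via vinylcyclobutenone 11 (not isolated), via dienylketene 12 (not isolated), via cyclohexadienone 13 (not isolated)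
Conditions: 9 (3 equiv), toluene, sealed tube, 120 → 140 °C
Reagents that add atoms: none
Why: Heating should open 6 by a conrotatory four-electron electrocyclic reaction to vinylketene 10, whose ketene C=C bond adds alkyne 9 in a [2+2] cycloaddition to give 11; a second four-electron opening gives dienylketene 12, which cyclizes to 13 and enolizes to 14. The closest known reaction is the Danheiser benzannulation of cyclobutenones with alkoxy- and siloxyalkynes; because the oxygen at ring carbon 3 makes 6 a vinylogous ester, a higher temperature than for 3-alkylcyclobutenones is planned. Ring B is closed by a thermal disrotatory six-electron electrocyclization that forms B3–B4, after the [2+2] step has formed B4–B5 and B6–B1; both four-membered rings are transient. No stereocentre results, since the sp3 carbon of 11 becomes sp2 on ring opening. The step needs regioselectivity in the [2+2] event, and the polarization of ynol ether 9 secures it: its nucleophilic methyl-bearing carbon bonds to the ketene carbonyl carbon, so the methyl group ends up beside the new hydroxyl (B5) and the methoxy group one carbon further on (B6), and the remaining positions are dictated by how the atoms of 6 are already linked. It also needs the dienylketene with its vinyl and ketenyl groups cis, which reversible opening of 11 supplies, and the methyl ynol ether, having no β-hydrogen in its alkyl group, cannot fragment by a retro-ene path at this temperature.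

Step 5
Reactants: 14 3-methoxy-4-(methoxymethyl)-2-methyl-5-{[tri(propan-2-yl)silyl]oxy}phenol; 15 butanoyl chloride
Product: 16 3-methoxy-4-(methoxymethyl)-2-methyl-5-{[tri(propan-2-yl)silyl]oxy}phenyl butanoate
Conditions: Et3N, 4-(dimethylamino)pyridine (cat.), CH2Cl2, 0 °C
Reagents that add atoms: none
Why: Nucleophile-catalysed O-acylation of the only free hydroxyl under basic conditions, which avoids any acid that could ionize the trioxygenated benzylic ether while the nucleophilic ring carbon B3 is still unsubstituted.

Step 6
Reactants: 16 3-methoxy-4-(methoxymethyl)-2-methyl-5-{[tri(propan-2-yl)silyl]oxy}phenyl butanoate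
Product: 17 1-[2-hydroxy-4-methoxy-5-(methoxymethyl)-3-methyl-6-{[tri(propan-2-yl)silyl]oxy}phenyl]butan-1-one
Conditions: hν (254 nm), degassed cyclohexane, 20 °C
Reagents that add atoms: none
Why: Photo-Fries rearrangement: homolysis of the aryl O–acyl bond and recombination within the solvent cage at B3, the only unblocked ortho or para carbon, followed by enolization, should move the butanoyl group to carbon without Lewis acid, and the hydrogen-bonded o-hydroxyaryl ketone is photostable.

Step 7
Reactants: 17 1-[2-hydroxy-4-methoxy-5-(methoxymethyl)-3-methyl-6-{[tri(propan-2-yl)silyl]oxy}phenyl]butan-1-one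
Product: 18 1-[2,6-dihydroxy-4-methoxy-3-(methoxymethyl)-5-methylphenyl]butan-1-one
Conditions: Bu4NF, AcOH, THF, 0 °C
Reagents that add atoms: none
Why: Fluoride-induced cleavage of the aryl silyl ether, buffered by acetic acid, should free the B2 hydroxyl without touching the aryl methyl ether or the benzylic methyl ether.

Step 8
Reactants: 19 2-methylbenzene-1,3,5-triol; 15 butanoyl chloride
Product: 20 1-(2,4,6-trihydroxy-3-methylphenyl)butan-1-one
Conditions: AlCl3, PhNO2/CH2Cl2, 0 → 40 °C; aq. HCl
Reagents that add atoms: none
Why: Friedel–Crafts acylation of the strongly activated phloroglucinol ring, in which the two free ring carbons are equivalent by symmetry and the AlCl3-complexed ketone deactivates the ring against a second acylation.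

Step 9
Reactants: 20 1-(2,4,6-trihydroxy-3-methylphenyl)butan-1-one; 21 1-bromo-3-methylbut-2-ene
Product: 22 rac-2-butanoyl-3,5-dihydroxy-4-methyl-4-(3-methylbut-2-en-1-yl)cyclohexa-2,5-dien-1-one
Conditions: NaOMe (2 equiv), MeOH, 0 °C → rt; aq. HCl
Reagents that add atoms: none
Why: Alkylative dearomatization of an acylphloroglucinol: the delocalized anion should be C-alkylated at its methyl-bearing carbon to create the quaternary carbon as a racemate (no stereocontrol is sought here), and the strongly acidic trione is separable from C–H- and O-alkylated isomers by extraction into aqueous NaHCO3.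

Step 10
Reactants: 22 rac-2-butanoyl-3,5-dihydroxy-4-methyl-4-(3-methylbut-2-en-1-yl)cyclohexa-2,5-dien-1-one
Product: 23 (4R)-2-butanoyl-3,5-dihydroxy-4-methyl-4-(3-methylbut-2-en-1-yl)cyclohexa-2,5-dien-1-one
Conditions: preparative SFC, amylose tris(3,5-dimethylphenylcarbamate) phase, CO2/MeOH (HCO2H additive)
Reagents that add atoms: none
Why: Resolution of enantiomers by chromatography on a chiral stationary phase, routine for acidic enolized triones of this kind, should deliver the (R) enantiomer, whose all-carbon quaternary centre cannot epimerize and whose configuration is to be confirmed by X-ray analysis of a heavy-atom amine salt.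

Step 11
Reactants: 18 1-[2,6-dihydroxy-4-methoxy-3-(methoxymethyl)-5-methylphenyl]butan-1-one; 23 (4R)-2-butanoyl-3,5-dihydroxy-4-methyl-4-(3-methylbut-2-en-1-yl)cyclohexa-2,5-dien-1-one
Product: 25 (4R)-2-butanoyl-6-[(3-butanoyl-2,4-dihydroxy-6-methoxy-5-methylphenyl)methyl]-3,5-dihydroxy-4-methyl-4-(3-methylbut-2-en-1-yl)cyclohexa-2,5-dien-1-one, via ortho-quinone methide 24 (not isolated)
Conditions: toluene, 4 Å MS, 90 °C
Reagents that add atoms: none
Why: Thermal loss of methanol from the o-hydroxybenzyl ether, assisted by the acidic trione, should give ortho-quinone methide 24, which undergoes Michael addition by the only hydrogen-bearing enol carbon of ring A in 23 and rearomatizes, a standard way to methylene-bridged acylphloroglucinols; the remote (R) centre is not involved.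

Compound list
1 | 3-methoxyprop-1-yne | COCC#C | starting material
2 | lithium 3-methoxyprop-1-yn-1-olate | [Li+].[O-]C#CCOC | intermediate
3 | [(3-methoxyprop-1-yn-1-yl)oxy]tri(propan-2-yl)silane | COCC#CO[Si](C(C)C)(C(C)C)C(C)C | intermediate
4 | acetyl chloride | CC(=O)Cl | starting material
5 | ketene (ethenone) | C=C=O | intermediate
6 | 2-(methoxymethyl)-3-{[tri(propan-2-yl)silyl]oxy}cyclobut-2-en-1-one | COCC1=C(O[Si](C(C)C)(C(C)C)C(C)C)CC1=O | intermediate
7 | 2-chloro-1,1-dimethoxyethane | COC(CCl)OC | starting material
8 | sodium methoxyacetylide | [Na+].[C-]#COC | intermediate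
9 | 1-methoxyprop-1-yne | CC#COC | intermediate
10 | 2-(methoxymethyl)-3-{[tri(propan-2-yl)silyl]oxy}buta-1,3-dien-1-one | COCC(=C=O)C(=C)O[Si](C(C)C)(C(C)C)C(C)C | intermediate
11 | 3-methoxy-4-(methoxymethyl)-2-methyl-4-(1-{[tri(propan-2-yl)silyl]oxy}ethenyl)cyclobut-2-en-1-one (racemic) | COCC1(C(=C)O[Si](C(C)C)(C(C)C)C(C)C)C(OC)=C(C)C1=O | intermediate
12 | (3E)-3-methoxy-4-(methoxymethyl)-2-methyl-5-{[tri(propan-2-yl)silyl]oxy}hexa-1,3,5-trien-1-one | COC/C(C(=C)O[Si](C(C)C)(C(C)C)C(C)C)=C(OC)/C(C)=C=O | intermediate
13 | 3-methoxy-4-(methoxymethyl)-2-methyl-5-{[tri(propan-2-yl)silyl]oxy}cyclohexa-2,4-dien-1-one | COCC1=C(O[Si](C(C)C)(C(C)C)C(C)C)CC(=O)C(C)=C1OC | intermediate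
14 | 3-methoxy-4-(methoxymethyl)-2-methyl-5-{[tri(propan-2-yl)silyl]oxy}phenol | COCc1c(O[Si](C(C)C)(C(C)C)C(C)C)cc(O)c(C)c1OC | intermediate
15 | butanoyl chloride | CCCC(=O)Cl | starting material
16 | 3-methoxy-4-(methoxymethyl)-2-methyl-5-{[tri(propan-2-yl)silyl]oxy}phenyl butanoate | CCCC(=O)Oc1cc(O[Si](C(C)C)(C(C)C)C(C)C)c(COC)c(OC)c1C | intermediate
17 | 1-[2-hydroxy-4-methoxy-5-(methoxymethyl)-3-methyl-6-{[tri(propan-2-yl)silyl]oxy}phenyl]butan-1-one | CCCC(=O)c1c(O)c(C)c(OC)c(COC)c1O[Si](C(C)C)(C(C)C)C(C)C | intermediate
18 | 1-[2,6-dihydroxy-4-methoxy-3-(methoxymethyl)-5-methylphenyl]butan-1-one | CCCC(=O)c1c(O)c(C)c(OC)c(COC)c1O | intermediate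
19 | 2-methylbenzene-1,3,5-triol | Cc1c(O)cc(O)cc1O | starting material
20 | 1-(2,4,6-trihydroxy-3-methylphenyl)butan-1-one | CCCC(=O)c1c(O)cc(O)c(C)c1O | intermediate
21 | 1-bromo-3-methylbut-2-ene | CC(C)=CCBr | starting material
22 | rac-2-butanoyl-3,5-dihydroxy-4-methyl-4-(3-methylbut-2-en-1-yl)cyclohexa-2,5-dien-1-one | CCCC(=O)C1=C(O)C(C)(CC=C(C)C)C(O)=CC1=O | intermediate
23 | (4R)-2-butanoyl-3,5-dihydroxy-4-methyl-4-(3-methylbut-2-en-1-yl)cyclohexa-2,5-dien-1-one | CCCC(=O)C1=C(O)[C@](C)(CC=C(C)C)C(O)=CC1=O | intermediate
24 | 2-butanoyl-3-hydroxy-5-methoxy-4-methyl-6-methylidenecyclohexa-2,4-dien-1-one | CCCC(=O)C1=C(O)C(C)=C(OC)C(=C)C1=O | intermediate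
25 | (4R)-2-butanoyl-6-[(3-butanoyl-2,4-dihydroxy-6-methoxy-5-methylphenyl)methyl]-3,5-dihydroxy-4-methyl-4-(3-methylbut-2-en-1-yl)cyclohexa-2,5-dien-1-one | CCCC(=O)C1=C(O)[C@](C)(CC=C(C)C)C(O)=C(Cc2c(O)c(C(=O)CCC)c(O)c(C)c2OC)C1=O | target

Total step count: 11. Longest linear sequence: 7 steps (steps 1, 2, 4, 5, 6, 7, 11).

Steps most likely to fail

Step 4. The vinylogous-ester character of 6 may delay electrocyclic opening until the ynol ether oligomerizes, and the phenol formed may be acylated by the vinylketene or may alkylate itself through its benzylic ether. The fallback leaves the benzannulation aside and builds ring B from a phloroglucinol; it sets out from 20 and comes back to the route at 25, by way of quinone methide 24 of step 11. Methylation of the hydroxyl para to the ketone in 20 (Me2SO4, K2CO3, acetone; the two hydroxyls beside the ketone are held in hydrogen bonds) should give 1-(2,6-dihydroxy-4-methoxy-3-methylphenyl)butan-1-one F1. Mannich aminomethylation of its single free ring carbon with dimethylmethyleneiminium iodide (CH2Cl2, rt) should give 1-{3-[(dimethylamino)methyl]-2,6-dihydroxy-4-methoxy-5-methylphenyl}butan-1-one F2. Heating F2 with 23 in 1,4-dioxane at 90 °C should expel dimethylamine to form 24, which 23 traps as in step 11 to give 25.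

Step 6. Escape of the radical pair from the solvent cage (return to phenol 14) and competing photochemistry at the benzylic C–O bond may outrun recombination at the hindered carbon B3. The fallback replaces the rearrangement by directed ortho-metalation; it sets out from 14 and comes back at 17. Protection of 14 (chloromethyl methyl ether, iPr2NEt, CH2Cl2) should give [3-methoxy-5-(methoxymethoxy)-2-(methoxymethyl)-4-methylphenoxy]tri(propan-2-yl)silane F3. Lithiation at B3 between the two oxygens (sec-butyllithium, N,N,N′,N′-tetramethylethylenediamine, THF, −78 °C, cold enough to prevent silyl migration) and acylation with N-methoxy-N-methylbutanamide should give 1-[4-methoxy-2-(methoxymethoxy)-5-(methoxymethyl)-3-methyl-6-{[tri(propan-2-yl)silyl]oxy}phenyl]butan-1-one F4. Dilute HCl in methanol at rt should then remove the acetal to give 17; the benzylic methyl ether can only exchange with the solvent.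

Step 9. Alkylation at the unsubstituted ring carbon or at oxygen may outcompete attack at the methyl-bearing carbon, and over-alkylation may follow. The fallback builds the ring from an acyclic quaternary keto ester, so that the position of the prenyl group is fixed by connectivity; it sets out from 21 (with commercial methyl 2-methyl-3-oxobutanoate) and comes back at 22. C-Alkylation with 21 (K2CO3, acetone, reflux) should give methyl 2-acetyl-2,5-dimethylhex-4-enoate F5. Claisen acylation of its methyl-ketone enolate (LiN(SiMe3)2, 2 equiv, THF, −78 °C; 1-acetylimidazole) should give methyl 2,5-dimethyl-2-(3-oxobutanoyl)hex-4-enoate F6. Dianion formation (LiN(iPr)2, 2.2 equiv, THF, −78 °C → rt) should close the ring onto the ester to give the achiral 2-methyl-2-(3-methylbut-2-en-1-yl)cyclohexane-1,3,5-trione F7. C-Acylation with butanoic acid (N,N′-dicyclohexylcarbodiimide, 4-(dimethylamino)pyridine, CH2Cl2) at either of its two equivalent positions should give 22.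

Further compounds
F1 | step 4 | 1-(2,6-dihydroxy-4-methoxy-3-methylphenyl)butan-1-one | CCCC(=O)c1c(O)cc(OC)c(C)c1O
F2 | step 4 | 1-{3-[(dimethylamino)methyl]-2,6-dihydroxy-4-methoxy-5-methylphenyl}butan-1-one | CCCC(=O)c1c(O)c(C)c(OC)c(CN(C)C)c1O
F3 | step 6 | [3-methoxy-5-(methoxymethoxy)-2-(methoxymethyl)-4-methylphenoxy]tri(propan-2-yl)silane | COCOc1cc(O[Si](C(C)C)(C(C)C)C(C)C)c(COC)c(OC)c1C
F4 | step 6 | 1-[4-methoxy-2-(methoxymethoxy)-5-(methoxymethyl)-3-methyl-6-{[tri(propan-2-yl)silyl]oxy}phenyl]butan-1-one | CCCC(=O)c1c(OCOC)c(C)c(OC)c(COC)c1O[Si](C(C)C)(C(C)C)C(C)C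
F5 | step 9 | methyl 2-acetyl-2,5-dimethylhex-4-enoate (racemic) | COC(=O)C(C)(CC=C(C)C)C(C)=O
F6 | step 9 | methyl 2,5-dimethyl-2-(3-oxobutanoyl)hex-4-enoate (racemic) | COC(=O)C(C)(CC=C(C)C)C(=O)CC(C)=O
F7 | step 9 | 2-methyl-2-(3-methylbut-2-en-1-yl)cyclohexane-1,3,5-trione | CC(C)=CCC1(C)C(=O)CC(=O)CC1=O
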